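## Structural features

The target (12) is a 1,4-disubstituted tetralin. Ring A is an anisole-type benzene and ring B is the saturated ring C1–C4. C4 is joined by one C(sp3)–C(sp2) bond to C2′ of a 1-hydroxy-8-methoxynaphthalene, in which ring C carries the hydroxyl and ring D the methoxy group. The two stereocentres, the secondary benzylic carbinol C1 (S) and the diaryl methine C4 (R), are not neighbours: they sit 1,4 across ring B and are trans, so neither can be set from the other by a vicinal relay. The ring A methoxy group at C5 is peri to C4, and the C4–C2′ bond is flanked on its other side by the C1′ hydroxyl. This crowds the bond and pushes the naphthyl group into a pseudoaxial position on the half-chair of ring B. The fragile parts are the electron-rich naphthol (one-electron oxidation, quinone or quinone-methide formation, radical coupling), the benzylic carbinol (ionisation, dehydration and aromatisation under acid) and the doubly benzylic C4–H. The real difficulty is twofold: making the hindered C4–C2′ bond with control of configuration at C4, and placing oxygen at C1 on the face opposite the naphthyl group with no neighbouring group to direct it. The key step uses the fact that ring B bears nothing but the C1 hydroxyl besides the methine. C1 of the deoxy compound is the only unhindered benzylic methylene, it lies on the side of ring A remote from the methoxy group, and its pseudoaxial hydrogen points to the face anti to the pseudoaxial naphthyl group.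

## Logic of the disconnections

The C1–O bond of 12 is cut first. The carbinol is the most acid-sensitive group and C1 is the only functionalised atom of ring B besides the methine, so removing it gives 11, with one stereocentre fewer and no group that restricts earlier reagents. The forward step must pick one methylene hydrogen out of four, leave the C4 methine, both methyl ethers and the free naphthol alone, deliver oxygen trans to the naphthyl group and stop at the alcohol.

The naphthol O–H of 11 is traced back to the O–CH2OMe acetal bond of 10. The cut is placed before the oxidation so that acid is never applied once the benzylic carbinol exists. The acetal is needed earlier as a directing group and to keep the phenol out of the organometallic steps. The forward step only has to hydrolyse an aryl acetal in a molecule with no other acid-labile group.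

The C4–H and C3–H bonds of 10 (numbering of 12) are removed to give the C3=C4 alkene of 9. This erases the last stereocentre and turns the crowded sp3–sp2 bond into an sp2–sp2 bond that a cross-coupling can make. The forward step must add hydrogen to one enantioface of a hindered, twisted, trisubstituted aryl alkene with no anchoring group near the double bond.

The C4–C2′ bond of 9 is cut between the alkene carbon and the naphthalene. This is the convergent cut, giving a ten-carbon naphthalene half (5) and a ten-carbon tetralin half (8). The forward coupling must join a vinyl electrophile with a peri-methoxy group to an aryl nucleophile with an ortho-alkoxy group, so it needs a catalyst for hindered partners and a boron reagent that resists protodeboronation.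

The O–S bond of 8 is cut, through 7, back to 6. The carbonyl carbon of 6 becomes C4, and its position peri to the methoxy group fixes the regiochemistry of the tetralin half in a purchased compound. The forward step needs enolisation at the single α-methylene and O-selective sulfonylation.

The C2′–B bond of 5 is cut, through 4, back to 3. No halogen is needed because the acetal oxygen can direct metalation to the adjacent carbon. The forward demand is regiocontrol: the acetal must outcompete the methoxy group on the other ring as director.

The acetal O–C bond of 3 and then the methyl O–C bond of 2 are cut to reach 1. Both naphthalene oxygens and their peri relationship come from a symmetrical purchased diol. The forward demand is to differentiate two equivalent hydroxyls, which the large gap between the first and second acidity of 1 allows.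

## Other disconnections considered

Alternative 1: The cut is the C2–C3 bond of ring B, read as an alkene. It leads back to diene A2, an anisole whose two adjacent ring carbons carry a 1-(silyloxy)allyl group and a 1-(naphthyl)allyl group. Forward, the second-generation Grubbs catalyst would load onto one terminal vinyl group, and cycloaddition and cycloreversion with the other would expel the two terminal methylene groups and close ring B as the 1,4-dihydronaphthalene A1. Alkene hydrogenation, desilylation and acetal removal would follow.
- In favour: closing a six-membered ring between two ortho-held vinyl groups is among the most dependable metathesis reactions. Both stereocentres are made before the ring exists, by separate reactions whose sense can be chosen. On predictability of site and configuration this plan is better than the chosen one.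
- Against: A1 has a leaving group at C1 and a doubly benzylic, allylic hydrogen at C4 on a ring that becomes a naphthalene by loss of the silyloxy group. Double-bond migration by ruthenium hydrides or traces of acid therefore threatens aromatisation. The later hydrogenation must spare an allylic, benzylic C–O bond. A2 needs three contiguous substituents on ring A, two of them vinyl-bearing benzylic stereocentres, which means a long linear build.
- Comparison: structurally it constructs ring B, which the chosen plan buys as a tetralone. Mechanistically the metathesis is the better understood event and the hydroxylation the more direct one. In step economy it is behind: three steps after the key step against none, and a longer approach to A2 than to 11.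

Alternative 2: The cuts are C4′–C4a′ and C1′–C8a′ of ring C. They lead back to ester A4, a but-2-enoate carrying the silyl-protected trans-tetralol at its α-carbon, and to 3-bromoanisole A5. Forward, lithium 2,2,6,6-tetramethylpiperidide would deprotonate the γ-methyl group of A4 and convert A5 into 3-methoxybenzyne A6. The dienolate γ-carbon would add to the aryne carbon meta to the methoxy group, and the aryllithium formed next to that group would attack the ester. Loss of alkoxide and tautomerisation would give naphthol A3, and desilylation would finish.
- In favour: ring C and its peri-oxygenation arise in one operation from a cheap aryl bromide, with regiochemistry set by the methoxy group. The crowded C4–C2′ bond is never made by cross-coupling, and no hindered alkene has to be hydrogenated asymmetrically. On these two points it is better than the chosen plan. The end game (one fluoride step, harmless to the carbinol) is nearly equal to the chosen plan's.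
- Against: A4 must already contain both stereocentres, so the 1,4-trans problem is only moved to the front, onto a tetralin with a carbon substituent, with no short solution in view. The medium is strongly basic. The dienolate can also react at its α-carbon, the amide base can add to A6, and the aryl anion can be protonated before it acylates, so such annulations tend to be moderate in efficiency.
- Comparison: structurally it builds a naphthalene that the chosen plan buys intact. Mechanistically it is polar, stoichiometric and strongly basic against mild catalytic steps. In step economy it is behind because of the length of the route to A4.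

Alternative 3: The cuts are C1–C2 and C3–C4 of ring B, a retro-[4+2]. They lead back to aldehyde A8 and 3-acryloyloxazolidin-2-one A9. Forward, 365 nm light would excite A8, a 1,5-hydrogen shift from the diarylmethylene to the carbonyl oxygen would give the hydroxy-o-quinodimethane, and this would add endo to A9 bound to TiCl2(Oi-Pr)2 and a TADDOL ligand (tetravalent titanium) to give the all-cis adduct A7.
- In favour: ring B, two C–C bonds and three stereocentres form in one catalyst-controlled step. The C1 oxygen is built in, so no C–H oxidation is needed, and C4 is set in the same event, so no asymmetric hydrogenation is needed. A8 is assembled through an unhindered benzylic methylene. On convergence and on setting both ring stereocentres at once it is better than the chosen plan.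
- Against: A7 has the hydroxyl cis to the aryl group, so C1 must be inverted. It also carries an extra acyl carbon at C2 that must be cut off by imide cleavage and radical decarboxylation of a β-hydroxy acid that is prone to dehydration and aromatisation. The dialkoxynaphthalene is a lower-energy triplet acceptor that may quench the excited aldehyde before hydrogen transfer. The bulky aryl group on the diene terminus may erode reactivity and endo control.
- Comparison: structurally it is the most ambitious ring construction of the four. Mechanistically it depends on a photochemical step with an internal quencher. In step economy it loses after the key step, with at least four or five corrective steps against none.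

Key step: step 8

Remark: 1 and 6 are taken as purchasable. The hydroxylated carbon is C4 of the tetralinyl unit in the numbering of 11 and C1 in the numbering of 12; the numbering of 12 is used for ring B throughout.
Remark: the naphthol is unmasked before the oxidation so that no acid meets the benzylic carbinol. For that reason a dioxygen-dependent monooxygenase is specified and a peroxide-driven peroxygenase, which also acts as a phenol peroxidase, is set aside.
Remark: the (S) ligand is written in step 6; if a test hydrogenation shows the opposite sense, its (R) antipode is used.

## Route

Step 1
Reactants: 1 naphthalene-1,8-diol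
Product: 2 8-methoxynaphthalen-1-ol
Conditions: MeI (1.05 equiv), K2CO3 (1.1 equiv), acetone, 25 to 56 °C
Reagents that add atoms: iodomethane, CI
Why: Williamson etherification; the monoanion of 1 is stabilised by a peri hydrogen bond and forms easily, while the remaining hydroxyl of 2 is hydrogen-bonded to the new methoxy oxygen and far less acidic, so one equivalent of MeI with a weak base should stop at the monoether.

Step 2
Reactants: 2 8-methoxynaphthalen-1-ol
Product: 3 1-methoxy-8-(methoxymethoxy)naphthalene
Conditions: NaH, MOMCl, DMF, 0 to 25 °C
Reagents that add atoms: chloromethyl methyl ether, COCCl
Why: O-alkylation of the sodium naphtholate by the chloromethyl ether; NaH is used because the peri hydrogen-bonded hydroxyl is deprotonated sluggishly by amine bases, and the acetal is wanted as the stronger ortho director for step 3.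

Step 3
Reactants: 3 1-methoxy-8-(methoxymethoxy)naphthalene
Product: 5 2-[8-methoxy-1-(methoxymethoxy)naphthalen-2-yl]-4,4,5,5-tetramethyl-1,3,2-dioxaborolane, via aryllithium 4 (not isolated)
Conditions: n-BuLi, TMEDA, Et2O, 0 to 25 °C; then i-PrOBpin, −78 to 25 °C; aqueous work-up
Reagents that add atoms: 2-isopropoxy-4,4,5,5-tetramethyl-1,3,2-dioxaborolane, CC(C)OB1OC(C)(C)C(C)(C)O1
Why: Directed ortho-metalation and borate trapping; the two acetal oxygens chelate lithium better than the single methoxy oxygen, so deprotonation should occur at the carbon next to the OMOM group and not next to the methoxy group, and the aryllithium displaces isopropoxide from boron.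

Step 4
Reactants: 6 8-methoxy-3,4-dihydronaphthalen-1(2H)-one (8-methoxy-1-tetralone)
Product: 8 enol triflate (8-methoxy-3,4-dihydronaphthalen-1-yl trifluoromethanesulfonate), via potassium enolate 7 (not isolated)
Conditions: KN(SiMe3)2, THF, −78 °C; then PhNTf2, −78 to 0 °C
Reagents that add atoms: N-phenylbis(trifluoromethanesulfonimide), FC(F)(F)S(=O)(=O)N(c1ccccc1)S(=O)(=O)C(F)(F)F
Why: Deprotonation at the only α-methylene and O-sulfonylation of the potassium enolate, the usual preparation of 1-tetralone enol triflates; a triflyl-transfer reagent is preferred to Tf2O so that electron-rich ring A is not exposed to a strong electrophile.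

Step 5
Reactants: 5 2-[8-methoxy-1-(methoxymethoxy)naphthalen-2-yl]-4,4,5,5-tetramethyl-1,3,2-dioxaborolane; 8 enol triflate (8-methoxy-3,4-dihydronaphthalen-1-yl trifluoromethanesulfonate)
Product: 9 8-methoxy-2-(8-methoxy-3,4-dihydronaphthalen-1-yl)-1-(methoxymethoxy)naphthalene
Conditions: Pd(OAc)2 (5 mol%), SPhos (10 mol%), K3PO4, toluene/H2O, 80 °C
Reagents that add atoms: none
Why: Suzuki–Miyaura coupling (oxidative addition of zerovalent palladium into the vinyl C–OTf bond, base-assisted transmetalation from boron, reductive elimination); the bulky electron-rich biarylphosphine is chosen because both partners carry an ortho or peri oxygen substituent, and the acetal and methyl ethers are inert to phosphate base.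

Step 6
Reactants: 9 8-methoxy-2-(8-methoxy-3,4-dihydronaphthalen-1-yl)-1-(methoxymethoxy)naphthalene
Product: 10 8-methoxy-1-(methoxymethoxy)-2-[(1R)-8-methoxy-1,2,3,4-tetrahydronaphthalen-1-yl]naphthalene
Conditions: [Ir(cod)((S)-tBu-PHOX)][B(C6H3(CF3)2)4] (2 mol%), H2 (50 bar), CH2Cl2, 25 °C
Reagents that add atoms: none
Why: Iridium-catalysed asymmetric hydrogenation of an unfunctionalised trisubstituted aryl alkene, a 1-substituted 3,4-dihydronaphthalene of the class for which cationic monovalent iridium N,P catalysts are standard; H2 adds syn to one enantioface under ligand control and sets the (R) methine, and early loss of the acetal in the acidic medium would be harmless because step 7 removes it.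

Step 7
Reactants: 10 8-methoxy-1-(methoxymethoxy)-2-[(1R)-8-methoxy-1,2,3,4-tetrahydronaphthalen-1-yl]naphthalene
Product: 11 8-methoxy-2-[(1R)-8-methoxy-1,2,3,4-tetrahydronaphthalen-1-yl]naphthalen-1-ol
Conditions: HCl (3 M aq.), MeOH/THF, 50 °C, under N2
Reagents that add atoms: none
Why: Acid-catalysed acetal exchange; protonation of the aryl MOM ether releases the naphthol and methanol captures the methoxymethyl cation, while the methine has no ionisable group and no benzylic carbinol is present yet, so the stereocentre is untouched.

Step 8
Reactants: 11 8-methoxy-2-[(1R)-8-methoxy-1,2,3,4-tetrahydronaphthalen-1-yl]naphthalen-1-ol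
Product: 12 (1S,4R)-4-(1-hydroxy-8-methoxynaphthalen-2-yl)-5-methoxy-1,2,3,4-tetrahydronaphthalen-1-ol
Conditions: cytochrome P450 BM3 (CYP102A1) variant selected from a mutant panel, NADP+ (cat.), D-glucose, glucose dehydrogenase, catalase, air, phosphate buffer pH 8.0, 5% DMSO, 25 °C
Reagents that add atoms: dioxygen, O=O
Why: The ferryl-oxo porphyrin radical cation of the haem (tetravalent iron) abstracts a hydrogen atom from the C1 methylene of 11 and the benzylic radical is hydroxylated by rebound on the same face, so one oxygen atom of O2 enters the C–O bond and the other leaves as water. The closest known reaction types are the P450 and peroxygenase hydroxylation of tetralin to 1-tetralol and the P450 hydroxylation of deoxypodophyllotoxin-type 1-aryltetralins at the ring methylene 1,4 to the aryl group, which places oxygen trans to that group and tolerates a free phenol on it. No ring is closed and no skeletal bond is formed. The new stereocentre C1 (S) is controlled first by the binding pocket, which must present the methylene remote from the ring A methoxy group to the iron with the naphthyl group turned away. It is supported by the substrate: peri strain holds the naphthyl group pseudoaxial, so the pseudoaxial C1–H on the opposite face is both aligned with the ring A π system and open, and abstraction and rebound there give the trans carbinol. Site selectivity is needed against the C4 methine, the two O-methyl groups and the naphthol ring; the C4–H is pseudoequatorial, lies near the plane of ring A and is buried between two arenes and the peri-methoxy group, so it is poorly activated and hard to reach. A monooxygenase driven by NADPH and O2 is used so that no peroxidase-type phenol oxidation is invited, catalase removes H2O2 from uncoupled turnover, and the hydrogen bond from the naphthol O–H to its peri-methoxy oxygen slows hydrogen abstraction from oxygen. Conversion is stopped short of completion to limit further oxidation of the carbinol to the ketone.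

## Compound list

1 | naphthalene-1,8-diol | Oc1cccc2cccc(O)c12 | starting material
2 | 8-methoxynaphthalen-1-ol | COc1cccc2cccc(O)c12 | intermediate
3 | 1-methoxy-8-(methoxymethoxy)naphthalene | COc1cccc2cccc(OCOC)c12 | intermediate
4 | [8-methoxy-1-(methoxymethoxy)naphthalen-2-yl]lithium (not isolated) | COc1cccc2ccc([Li])c(OCOC)c12 | intermediate
5 | 2-[8-methoxy-1-(methoxymethoxy)naphthalen-2-yl]-4,4,5,5-tetramethyl-1,3,2-dioxaborolane | COc1cccc2ccc(B3OC(C)(C)C(C)(C)O3)c(OCOC)c12 | intermediate
6 | 8-methoxy-3,4-dihydronaphthalen-1(2H)-one | COc1cccc2c1C(=O)CCC2 | starting material
7 | potassium 8-methoxy-3,4-dihydronaphthalen-1-olate (not isolated) | COc1cccc2c1C([O-])=CCC2.[K+] | intermediate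
8 | 8-methoxy-3,4-dihydronaphthalen-1-yl trifluoromethanesulfonate | COc1cccc2c1C(OS(=O)(=O)C(F)(F)F)=CCC2 | intermediate
9 | 8-methoxy-2-(8-methoxy-3,4-dihydronaphthalen-1-yl)-1-(methoxymethoxy)naphthalene | COc1cccc2c1C(c1ccc3cccc(OC)c3c1OCOC)=CCC2 | intermediate
10 | 8-methoxy-1-(methoxymethoxy)-2-[(1R)-8-methoxy-1,2,3,4-tetrahydronaphthalen-1-yl]naphthalene | COc1cccc2c1[C@@H](c1ccc3cccc(OC)c3c1OCOC)CCC2 | intermediate
11 | 8-methoxy-2-[(1R)-8-methoxy-1,2,3,4-tetrahydronaphthalen-1-yl]naphthalen-1-ol | COc1cccc2c1[C@@H](c1ccc3cccc(OC)c3c1O)CCC2 | intermediate
12 | (1S,4R)-4-(1-hydroxy-8-methoxynaphthalen-2-yl)-5-methoxy-1,2,3,4-tetrahydronaphthalen-1-ol | COc1cccc2c1[C@@H](c1ccc3cccc(OC)c3c1O)CC[C@@H]2O | target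

Total step count: 8. Longest linear sequence: 7 steps (steps 1, 2, 3, 5, 6, 7, 8); step 4 is a one-step branch that joins in step 5.

## Least certain steps

Step 8 (key step). The most likely failure is oxidation at the wrong place or on the wrong face:
- electron or hydrogen transfer from the naphthol, followed by coupling, ring hydroxylation para to the hydroxyl, or dehydrogenation toward a quinone methide that erases C4;
- O-demethylation;
- delivery of oxygen cis to the naphthyl group;
- further oxidation of the carbinol to the ketone;
- unproductive binding of the lipophilic substrate.

The cause is that each of these selectivities is left to a protein pocket not yet shaped for this substrate. The fallback replaces direct hydroxylation by chemical oxidation to the ketone and catalyst-controlled reduction. It sets out from 10, where the naphthol is still masked. Benzylic oxidation with t-BuOOH and catalytic Rh2(cap)4 (dirhodium tetracaprolactamate, divalent rhodium) should convert the exposed methylene into (4R)-5-methoxy-4-[8-methoxy-1-(methoxymethoxy)naphthalen-2-yl]-3,4-dihydronaphthalen-1(2H)-one F1. The methine is protected by its poorly conjugated pseudoequatorial C–H bond and by crowding, and the stereocentre is γ to the carbonyl, so it cannot epimerise by enolisation. HCl in methanol removes the acetal at the ketone stage to give (4R)-4-(1-hydroxy-8-methoxynaphthalen-2-yl)-5-methoxy-3,4-dihydronaphthalen-1(2H)-one F2. Noyori transfer hydrogenation with RuCl(p-cymene)[(S,S)-TsDPEN] (divalent ruthenium) in HCO2H/Et3N, the antipode that gives (S)-1-tetralol from 1-tetralone, then reduces the ketone under catalyst control and returns to the route at 12.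

Step 6. The most likely failure is slow or poorly face-selective hydrogen delivery. The alkene is trisubstituted, twisted out of conjugation and flanked by a peri-methoxy and an ortho-acetal group. The acidic iridium hydride medium may also cause double-bond migration, or the acetal oxygens may bind the metal. The fallback replaces asymmetric catalysis by resolution and sets out from 9. Hydrogenation over Pd/C (H2, 10 bar, EtOAc/EtOH) gives racemic 8-methoxy-1-(methoxymethoxy)-2-(8-methoxy-1,2,3,4-tetrahydronaphthalen-1-yl)naphthalene F3. Acid removal of the acetal gives racemic 8-methoxy-2-(8-methoxy-1,2,3,4-tetrahydronaphthalen-1-yl)naphthalen-1-ol F4. Preparative chromatography on a chiral stationary phase separates the (R) enantiomer, which is 11, from the (S) enantiomer 8-methoxy-2-[(1S)-8-methoxy-1,2,3,4-tetrahydronaphthalen-1-yl]naphthalen-1-ol F5. The route is rejoined at 11.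

Step 5. The most likely failure is protodeboronation of the ortho-alkoxy boronate in aqueous base outrunning a slow transmetalation to a crowded vinylpalladium, together with hydrolysis of the triflate back to the ketone. The fallback replaces cross-coupling by carbonyl addition and dehydration and sets out from 3 and 6. Aryllithium 4, made from 3 as in step 3, is transmetalated with anhydrous CeCl3 (trivalent cerium) at −78 °C to suppress enolisation and added to 6. This gives the tertiary alcohol 8-methoxy-1-[8-methoxy-1-(methoxymethoxy)naphthalen-2-yl]-1,2,3,4-tetrahydronaphthalen-1-ol F6. Dehydration with the Burgess reagent in THF, which leaves the acetal intact and can only form the endocyclic alkene, returns to the route at 9. This path is shorter, but addition of a hindered aryl nucleophile to a peri-substituted enolisable ketone is judged less sure than the coupling.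

Step 3. The most likely failure is incomplete or misdirected metalation, with competition from the position next to the methoxy group, and loss of boron on purification. The fallback replaces directed metalation by halogen–metal exchange and sets out from 2. Amine-mediated ortho-bromination (NBS, catalytic i-Pr2NH, CH2Cl2) gives 2-bromo-8-methoxynaphthalen-1-ol F7. NaH and MOMCl give 2-bromo-8-methoxy-1-(methoxymethoxy)naphthalene F8. Bromine–lithium exchange with n-BuLi at −78 °C places the metal unambiguously and returns to the route at 4, which is quenched to 5 as in step 3.

## Further compounds

F1 | step 8 | (4R)-5-methoxy-4-[8-methoxy-1-(methoxymethoxy)naphthalen-2-yl]-3,4-dihydronaphthalen-1(2H)-one | COc1cccc2c1[C@@H](c1ccc3cccc(OC)c3c1OCOC)CCC2=O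
F2 | step 8 | (4R)-4-(1-hydroxy-8-methoxynaphthalen-2-yl)-5-methoxy-3,4-dihydronaphthalen-1(2H)-one | COc1cccc2c1[C@@H](c1ccc3cccc(OC)c3c1O)CCC2=O
F3 | step 6 | racemic 8-methoxy-1-(methoxymethoxy)-2-(8-methoxy-1,2,3,4-tetrahydronaphthalen-1-yl)naphthalene | COc1cccc2c1C(c1ccc3cccc(OC)c3c1OCOC)CCC2
F4 | step 6 | racemic 8-methoxy-2-(8-methoxy-1,2,3,4-tetrahydronaphthalen-1-yl)naphthalen-1-ol | COc1cccc2c1C(c1ccc3cccc(OC)c3c1O)CCC2
F5 | step 6 | 8-methoxy-2-[(1S)-8-methoxy-1,2,3,4-tetrahydronaphthalen-1-yl]naphthalen-1-ol | COc1cccc2c1[C@H](c1ccc3cccc(OC)c3c1O)CCC2
F6 | step 5 | 8-methoxy-1-[8-methoxy-1-(methoxymethoxy)naphthalen-2-yl]-1,2,3,4-tetrahydronaphthalen-1-ol (racemic) | COc1cccc2c1C(O)(c1ccc3cccc(OC)c3c1OCOC)CCC2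
F7 | step 3 | 2-bromo-8-methoxynaphthalen-1-ol | COc1cccc2ccc(Br)c(O)c12
F8 | step 3 | 2-bromo-8-methoxy-1-(methoxymethoxy)naphthalene | COc1cccc2ccc(Br)c(OCOC)c12
A1 | alternative 1 | tert-butyl{[(1S,4R)-5-methoxy-4-[8-methoxy-1-(methoxymethoxy)naphthalen-2-yl]-1,4-dihydronaphthalen-1-yl]oxy}dimethylsilane (trans) | COc1cccc2c1[C@@H](c1ccc3cccc(OC)c3c1OCOC)C=C[C@@H]2O[Si](C)(C)C(C)(C)C
A2 | alternative 1 | tert-butyl({(1S)-1-[3-methoxy-2-{(1R)-1-[8-methoxy-1-(methoxymethoxy)naphthalen-2-yl]prop-2-en-1-yl}phenyl]prop-2-en-1-yl}oxy)dimethylsilane | COc1cccc([C@H](C=C)O[Si](C)(C)C(C)(C)C)c1[C@H](C=C)c1ccc2cccc(OC)c2c1OCOC
A3 | alternative 2 | 2-[(1R,4S)-4-{[tert-butyl(dimethyl)silyl]oxy}-8-methoxy-1,2,3,4-tetrahydronaphthalen-1-yl]-8-methoxynaphthalen-1-ol | COc1cccc2c1[C@@H](c1ccc3cccc(OC)c3c1O)CC[C@@H]2O[Si](C)(C)C(C)(C)C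
A4 | alternative 2 | methyl 2-[(1S,4S)-4-{[tert-butyl(dimethyl)silyl]oxy}-8-methoxy-1,2,3,4-tetrahydronaphthalen-1-yl]but-2-enoate (trans on the ring; alkene geometry not defined) | COc1cccc2c1[C@@H](C(=CC)C(=O)OC)CC[C@@H]2O[Si](C)(C)C(C)(C)C
A5 | alternative 2 | 3-bromoanisole | COc1cccc(Br)c1
A6 | alternative 2 | 3-methoxybenzyne (1-methoxy-2,3-didehydrobenzene) | COC1=CC=CC#C1
A7 | alternative 3 | 3-{[all-cis-1-hydroxy-5-methoxy-4-[8-methoxy-1-(methoxymethoxy)naphthalen-2-yl]-1,2,3,4-tetrahydronaphthalen-2-yl]carbonyl}-1,3-oxazolidin-2-one (absolute configuration as in the SMILES) | COc1cccc2c1[C@@H](c1ccc3cccc(OC)c3c1OCOC)C[C@@H](C(=O)N1CCOC1=O)[C@H]2O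
A8 | alternative 3 | 3-methoxy-2-{[8-methoxy-1-(methoxymethoxy)naphthalen-2-yl]methyl}benzaldehyde | COc1cccc(C=O)c1Cc1ccc2cccc(OC)c2c1OCOC
A9 | alternative 3 | 3-acryloyl-1,3-oxazolidin-2-one | C=CC(=O)N1CCOC1=O
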